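**Retrosynthetic overview**
- The strategy rests on ring A: a hexasubstituted benzene in which C5, C6, C7 and C8 all carry oxygen (O5 para to O8), while its sixth bond, C4a=C8a, is the C5=C6 double bond of the γ-pyranone ring C. These four oxygenated carbons are taken in one piece from a squarate ester.
- Ring A is disconnected at C5–C4a (6π electrocyclization of a dienylketene) and at C8–C8a (addition of a C6-metalated 2-aryl-3-methoxy-4-pyranone to di-tert-butyl squarate).
- The 2-aryl-4-pyranone comes from Suzuki coupling of 2-bromo-3-methoxy-4-pyranone (from pyromeconic acid) with the ring B boronic acid (from 3,4-bis(benzyloxy)benzaldehyde).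
- Ring order: rings B and C are bought and joined first; ring A is closed last. The end game is tert-butyl cleavage, 7-O-benzylation, 6-O-methylation and hydrogenolysis.

Key step: step 9

Assumption: compounds 1, 9 and 13 are taken as purchasable. A tert-butyl group lost during step 9 would not matter, because step 10 removes both.

**Route**

Step 1
Reactants: 1 3,4-bis(benzyloxy)benzaldehyde
Product: 3 3,4-bis(benzyloxy)phenol, via aryl formate 2 (not isolated)
Conditions: mCPBA, CH2Cl2, 0 °C to rt; aq NaHCO3 wash; then K2CO3 (cat.), MeOH, rt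
Reagents that add atoms: mCPBA (3-chloroperoxybenzoic acid), O=C(OO)c1cccc(Cl)c1
Why: Baeyer–Villiger oxidation of an electron-rich benzaldehyde, in which the aryl group bearing a para benzyloxy donor migrates in preference to hydrogen, should give the formate, and mild base-catalysed methanolysis then frees the phenol without touching the benzyl ethers.

Step 2
Reactants: 3 3,4-bis(benzyloxy)phenol
Product: 4 1,2-bis(benzyloxy)-4-methoxybenzene
Conditions: MeI, K2CO3, acetone, reflux
Reagents that add atoms: iodomethane, CI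
Why: Williamson O-methylation of the only free phenol should proceed cleanly under standard carbonate conditions.

Step 3
Reactants: 4 1,2-bis(benzyloxy)-4-methoxybenzene
Product: 5 1,2-bis(benzyloxy)-4-bromo-5-methoxybenzene
Conditions: NBS, MeCN, 0 °C to rt
Reagents that add atoms: N-bromosuccinimide, O=C1CCC(=O)N1Br
Why: Electrophilic aromatic bromination should go to the one unhindered position that is ortho to the methoxy group and para to a benzyloxy group, as in the bromination of 1,2,4-trialkoxybenzenes, whereas the other doubly activated site is flanked by two ether groups.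

Step 4
Reactants: 5 1,2-bis(benzyloxy)-4-bromo-5-methoxybenzene
Product: 8 [4,5-bis(benzyloxy)-2-methoxyphenyl]boronic acid, via aryllithium 6 (not isolated), via lithium aryltriisopropoxyborate 7 (not isolated)
Conditions: n-BuLi, THF, −78 °C; B(OiPr)3, −78 °C to rt; aq HCl
Reagents that add atoms: triisopropyl borate, CC(C)OB(OC(C)C)OC(C)C; water, O
Why: Lithium–bromine exchange at −78 °C is much faster than benzylic deprotonation and gives an aryllithium stabilised by the ortho methoxy group, which is borylated and hydrolysed to the boronic acid.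

Step 5
Reactants: 9 3-hydroxy-4H-pyran-4-one (pyromeconic acid)
Product: 10 2-bromo-3-hydroxy-4H-pyran-4-one
Conditions: NBS, MeCN, 0 °C to rt
Reagents that add atoms: N-bromosuccinimide, O=C1CCC(=O)N1Br
Why: Electrophilic bromination of the enol should occur at C2, the nucleophilic β-carbon of the C3 enol, which is the site at which 3-hydroxy-4-pyranones take up electrophiles in general.

Step 6
Reactants: 10 2-bromo-3-hydroxy-4H-pyran-4-one
Product: 11 2-bromo-3-methoxy-4H-pyran-4-one
Conditions: MeI, K2CO3, acetone, rt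
Reagents that add atoms: iodomethane, CI
Why: Williamson O-methylation of the acidic enolic hydroxyl with excess iodomethane under mild carbonate conditions should outpace any displacement of the vinylogous acyl bromide.

Step 7
Reactants: 8 [4,5-bis(benzyloxy)-2-methoxyphenyl]boronic acid; 11 2-bromo-3-methoxy-4H-pyran-4-one
Product: 12 2-[4,5-bis(benzyloxy)-2-methoxyphenyl]-3-methoxy-4H-pyran-4-one
Conditions: Pd(PPh3)4 (cat., zerovalent palladium), Na2CO3, DME/H2O, 80 °C
Reagents that add atoms: none
Why: Suzuki–Miyaura cross-coupling should join rings B and C because the C2–Br bond is a vinylogous acyl bromide that adds readily to zerovalent palladium and the electron-rich boronic acid transmetalates under mild carbonate conditions.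

Step 8
Reactants: 12 2-[4,5-bis(benzyloxy)-2-methoxyphenyl]-3-methoxy-4H-pyran-4-one; 13 di-tert-butyl squarate (3,4-di-tert-butoxycyclobut-3-ene-1,2-dione)
Product: 16 2,3-di-tert-butoxy-4-methoxy-4-{6-[4,5-bis(benzyloxy)-2-methoxyphenyl]-5-methoxy-4-oxo-4H-pyran-2-yl}cyclobut-2-en-1-one (racemic), via 6-lithiopyranone 14 (not isolated), via lithium alkoxide 15 (not isolated)
Conditions: LiTMP (from n-BuLi and 2,2,6,6-tetramethylpiperidine), THF, −78 °C; cannulated into 13, THF, −78 °C; then MeOTf, −78 to 0 °C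
Reagents that add atoms: methyl trifluoromethanesulfonate, COS(=O)(=O)C(F)(F)F
Why: The hindered amide should remove the pyranone C6 hydrogen, the only C–H on a carbon bonded to the ring oxygen and the site at which 4-pyranones and chromones are metalated by tetramethylpiperidide bases, after which the alkenyllithium adds 1,2 to one carbonyl of the symmetric squarate and the tertiary lithium alkoxide is O-methylated in the same flask, the new quaternary carbinol carbon forming as a racemate because nothing chiral is present.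

Step 9
Reactants: 16 2,3-di-tert-butoxy-4-methoxy-4-{6-[4,5-bis(benzyloxy)-2-methoxyphenyl]-5-methoxy-4-oxo-4H-pyran-2-yl}cyclobut-2-en-1-one
Product: 19 2-[4,5-bis(benzyloxy)-2-methoxyphenyl]-6,7-di-tert-butoxy-5-hydroxy-3,8-dimethoxy-4H-chromen-4-one, via dienylketene 17 (not isolated), via cyclohexadienone 18 (not isolated)
Conditions: toluene (degassed), 110 °C, argon
Reagents that add atoms: none
Why: Heating should break the cyclobutenone C1–C4 bond in a conrotatory 4π opening in which the C4 methoxy group turns outward, so that the pyranonyl group sits cis to the ketene in 17; the ketene C=C, the central C=C and the pyranone C5=C6 bond then close ring A as a six-membered carbocycle by thermal disrotatory 6π electrocyclization, the ketene carbon bonding to pyranone C5 to form the flavone C5–C4a bond in 18. Shift of the doubly activated C4a hydrogen of 18 to the C5 oxygen then aromatizes ring A, leaving the former ketene oxygen as the chelated 5-hydroxyl and the trapped carbinol oxygen as the 8-methoxy group. The closest known reaction type is the thermal ring expansion of squarate-derived 4-alkenyl- and 4-heteroaryl-4-alkoxycyclobutenones to hydroquinone monoethers, here with the weakly aromatic γ-pyranone C=C acting as the alkenyl group. No stereocenter results, since the racemic carbinol carbon of 16 becomes sp2 C8 and the C4a center of 18 disappears on tautomerization. The step needs outward rotation of the methoxy group and 6π closure ahead of other ketene reactions; the donor oxygen at C4 secures the first, and the fact that pyranone C5–H is the only position within reach of the ketene carbon secures a single regioisomer.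

Step 10
Reactants: 19 2-[4,5-bis(benzyloxy)-2-methoxyphenyl]-6,7-di-tert-butoxy-5-hydroxy-3,8-dimethoxy-4H-chromen-4-one
Product: 20 2-[4,5-bis(benzyloxy)-2-methoxyphenyl]-5,6,7-trihydroxy-3,8-dimethoxy-4H-chromen-4-one
Conditions: TFA, CH2Cl2, 0 °C, argon
Reagents that add atoms: none
Why: Acid-mediated cleavage of the two aryl tert-butyl ethers through the tert-butyl cation (lost as isobutene) should be fast at 0 °C, conditions under which aryl benzyl and methyl ethers are retained.

Step 11
Reactants: 20 2-[4,5-bis(benzyloxy)-2-methoxyphenyl]-5,6,7-trihydroxy-3,8-dimethoxy-4H-chromen-4-one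
Product: 21 7-(benzyloxy)-2-[4,5-bis(benzyloxy)-2-methoxyphenyl]-5,6-dihydroxy-3,8-dimethoxy-4H-chromen-4-one
Conditions: BnBr (1.05 equiv), K2CO3 (1.1 equiv), DMF (degassed), rt, argon
Reagents that add atoms: benzyl bromide, BrCc1ccccc1
Why: Williamson alkylation with one equivalent of base should select the 7-hydroxyl, the most acidic phenol because it is para to the C4 carbonyl through C4a, as is usual for 5,6,7-trihydroxyflavones, while the 5-hydroxyl is tied up in a hydrogen bond to the carbonyl.

Step 12
Reactants: 21 7-(benzyloxy)-2-[4,5-bis(benzyloxy)-2-methoxyphenyl]-5,6-dihydroxy-3,8-dimethoxy-4H-chromen-4-one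
Product: 22 7-(benzyloxy)-2-[4,5-bis(benzyloxy)-2-methoxyphenyl]-5-hydroxy-3,6,8-trimethoxy-4H-chromen-4-one
Conditions: MeI, K2CO3, acetone, 40 °C, argon
Reagents that add atoms: iodomethane, CI
Why: Williamson methylation should take place only at the 6-hydroxyl, since the 5-hydroxyl chelated to the C4 carbonyl is alkylated only under forcing conditions.

Step 13
Reactants: 22 7-(benzyloxy)-2-[4,5-bis(benzyloxy)-2-methoxyphenyl]-5-hydroxy-3,6,8-trimethoxy-4H-chromen-4-one
Product: 23 5,7,4',5'-tetrahydroxy-3,6,8,2'-tetramethoxyflavone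
Conditions: H2 (1 atm), Pd/C, EtOAc/MeOH, rt
Reagents that add atoms: none
Why: Catalytic hydrogenolysis should remove the three benzyl ethers as toluene while the methyl ethers and the tetrasubstituted C2=C3 bond of the flavone stay intact.

**Compound list**

1 | 3,4-bis(benzyloxy)benzaldehyde | O=Cc1ccc(OCc2ccccc2)c(OCc2ccccc2)c1 | starting material
2 | 3,4-bis(benzyloxy)phenyl formate | O=COc1ccc(OCc2ccccc2)c(OCc2ccccc2)c1 | intermediate
3 | 3,4-bis(benzyloxy)phenol | Oc1ccc(OCc2ccccc2)c(OCc2ccccc2)c1 | intermediate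
4 | 1,2-bis(benzyloxy)-4-methoxybenzene | COc1ccc(OCc2ccccc2)c(OCc2ccccc2)c1 | intermediate
5 | 1,2-bis(benzyloxy)-4-bromo-5-methoxybenzene | COc1cc(OCc2ccccc2)c(OCc2ccccc2)cc1Br | intermediate
6 | [4,5-bis(benzyloxy)-2-methoxyphenyl]lithium | [Li]c1cc(OCc2ccccc2)c(OCc2ccccc2)cc1OC | intermediate
7 | lithium [4,5-bis(benzyloxy)-2-methoxyphenyl]tri(propan-2-yloxy)borate | [Li+].COc1cc(OCc2ccccc2)c(OCc2ccccc2)cc1[B-](OC(C)C)(OC(C)C)OC(C)C | intermediate
8 | [4,5-bis(benzyloxy)-2-methoxyphenyl]boronic acid | COc1cc(OCc2ccccc2)c(OCc2ccccc2)cc1B(O)O | intermediate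
9 | 3-hydroxy-4H-pyran-4-one (pyromeconic acid) | O=c1ccocc1O | starting material
10 | 2-bromo-3-hydroxy-4H-pyran-4-one | O=c1ccoc(Br)c1O | intermediate
11 | 2-bromo-3-methoxy-4H-pyran-4-one | COc1c(Br)occc1=O | intermediate
12 | 2-[4,5-bis(benzyloxy)-2-methoxyphenyl]-3-methoxy-4H-pyran-4-one | COc1cc(OCc2ccccc2)c(OCc2ccccc2)cc1-c1occc(=O)c1OC | intermediate
13 | di-tert-butyl squarate (3,4-di-tert-butoxycyclobut-3-ene-1,2-dione) | CC(C)(C)OC1=C(OC(C)(C)C)C(=O)C1=O | starting material
14 | {6-[4,5-bis(benzyloxy)-2-methoxyphenyl]-5-methoxy-4-oxo-4H-pyran-2-yl}lithium | [Li]c1cc(=O)c(OC)c(-c2cc(OCc3ccccc3)c(OCc3ccccc3)cc2OC)o1 | intermediate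
15 | lithium 2,3-di-tert-butoxy-1-{6-[4,5-bis(benzyloxy)-2-methoxyphenyl]-5-methoxy-4-oxo-4H-pyran-2-yl}-4-oxocyclobut-2-en-1-olate (racemic) | [Li]OC1(c2cc(=O)c(OC)c(-c3cc(OCc4ccccc4)c(OCc4ccccc4)cc3OC)o2)C(OC(C)(C)C)=C(OC(C)(C)C)C1=O | intermediate
16 | 2,3-di-tert-butoxy-4-methoxy-4-{6-[4,5-bis(benzyloxy)-2-methoxyphenyl]-5-methoxy-4-oxo-4H-pyran-2-yl}cyclobut-2-en-1-one (racemic) | COC1(c2cc(=O)c(OC)c(-c3cc(OCc4ccccc4)c(OCc4ccccc4)cc3OC)o2)C(OC(C)(C)C)=C(OC(C)(C)C)C1=O | intermediate
17 | (3Z)-2,3-di-tert-butoxy-4-methoxy-4-{6-[4,5-bis(benzyloxy)-2-methoxyphenyl]-5-methoxy-4-oxo-4H-pyran-2-yl}buta-1,3-dien-1-one (dienylketene, pyranonyl cis to the ketene) | O=C=C(OC(C)(C)C)/C(OC(C)(C)C)=C(/OC)c1cc(=O)c(OC)c(-c2cc(OCc3ccccc3)c(OCc3ccccc3)cc2OC)o1 | intermediate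
18 | 2-[4,5-bis(benzyloxy)-2-methoxyphenyl]-6,7-di-tert-butoxy-3,8-dimethoxy-4aH-chromene-4,5-dione (racemic at C4a) | COC1=C2OC(-c3cc(OCc4ccccc4)c(OCc4ccccc4)cc3OC)=C(OC)C(=O)C2C(=O)C(OC(C)(C)C)=C1OC(C)(C)C | intermediate
19 | 2-[4,5-bis(benzyloxy)-2-methoxyphenyl]-6,7-di-tert-butoxy-5-hydroxy-3,8-dimethoxy-4H-chromen-4-one | COc1cc(OCc2ccccc2)c(OCc2ccccc2)cc1-c1oc2c(OC)c(OC(C)(C)C)c(OC(C)(C)C)c(O)c2c(=O)c1OC | intermediate
20 | 2-[4,5-bis(benzyloxy)-2-methoxyphenyl]-5,6,7-trihydroxy-3,8-dimethoxy-4H-chromen-4-one | COc1cc(OCc2ccccc2)c(OCc2ccccc2)cc1-c1oc2c(OC)c(O)c(O)c(O)c2c(=O)c1OC | intermediate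
21 | 7-(benzyloxy)-2-[4,5-bis(benzyloxy)-2-methoxyphenyl]-5,6-dihydroxy-3,8-dimethoxy-4H-chromen-4-one | COc1cc(OCc2ccccc2)c(OCc2ccccc2)cc1-c1oc2c(OC)c(OCc3ccccc3)c(O)c(O)c2c(=O)c1OC | intermediate
22 | 7-(benzyloxy)-2-[4,5-bis(benzyloxy)-2-methoxyphenyl]-5-hydroxy-3,6,8-trimethoxy-4H-chromen-4-one | COc1cc(OCc2ccccc2)c(OCc2ccccc2)cc1-c1oc2c(OC)c(OCc3ccccc3)c(OC)c(O)c2c(=O)c1OC | intermediate
23 | 5,7,4',5'-tetrahydroxy-3,6,8,2'-tetramethoxyflavone | COc1cc(O)c(O)cc1-c1oc2c(OC)c(O)c(OC)c(O)c2c(=O)c1OC | target

**Step count and risks**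

Total step count: 13. Longest linear sequence: 11 steps (steps 1 to 4 and 7 to 13).

Steps most likely to fail:

1. Step 9. The tert-butyl enol ethers may shed isobutene at the temperature of ring opening before the ring has closed, or the ketene may be consumed by paths other than 6π closure. The fallback sets out from 12 and 13 and comes back at 19. It places the C8 methyl ether after the ring closure, so the ring expansion can be run on the free carbinol, which is the best documented form of this reaction. The adduct 15 formed as in step 8 would be quenched with aqueous NH4Cl instead of MeOTf to give carbinol F4. Thermolysis of F4 in degassed toluene under argon, with the hydroxyl turning outward, should give 2-[4,5-bis(benzyloxy)-2-methoxyphenyl]-6,7-di-tert-butoxy-5,8-dihydroxy-3-methoxy-4H-chromen-4-one, hydroquinone F5. Its non-chelated 8-hydroxyl would then be methylated selectively (MeI, K2CO3, acetone, argon) to reach 19, the 5-hydroxyl being held by the hydrogen bond to the carbonyl.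

2. Step 8. The lithiated pyranone may attack pyranone that is not yet metalated, metalation may go in part to C5 with ring opening, or the hindered tertiary alkoxide may be methylated incompletely. The fallback sets out from 12 and comes back at 16, and replaces direct lithiation by a halogen handle. Zincation at C6 with TMPZnCl·LiCl in THF at rt would give organozinc chloride F1, and iodine would convert it into 2-[4,5-bis(benzyloxy)-2-methoxyphenyl]-6-iodo-3-methoxy-4H-pyran-4-one, iodide F2. Iodine–magnesium exchange with iPrMgCl·LiCl at −40 °C would give pyranonylmagnesium chloride F3, which adds to 13 and gives after NH4Cl work-up the 4-hydroxycyclobutenone, carbinol F4. Methylation of the tertiary hydroxyl with MeI and Ag2O in MeCN leads to 16.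

3. Step 11. The 6-hydroxyl may be alkylated as well, and the pyrogallol-type triol may be oxidised by air under base. The fallback sets out from 20 and comes back at 21, and replaces direct selective alkylation by full protection and selective unmasking. Acetylation (Ac2O, pyridine) would give 2-[4,5-bis(benzyloxy)-2-methoxyphenyl]-3,8-dimethoxy-4-oxo-4H-chromene-5,6,7-triyl triacetate, triacetate F6. Thiolysis with PhSH and imidazole in NMP at 0 °C should remove only the 7-O-acetyl group, the aryl ester para to the carbonyl, to give the 7-hydroxy 5,6-diacetate, phenol F7. Mitsunobu benzylation (BnOH, PPh3, DIAD, THF) under neutral conditions would give the 7-benzyl ether 5,6-diacetate, benzyl ether F8. Methanolysis of both acetates (K2CO3, MeOH, argon) returns to 21.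

**Further compounds**

F1 | step 8 | chloro{6-[4,5-bis(benzyloxy)-2-methoxyphenyl]-5-methoxy-4-oxo-4H-pyran-2-yl}zinc (as its LiCl complex) | Cl[Zn]c1cc(=O)c(OC)c(-c2cc(OCc3ccccc3)c(OCc3ccccc3)cc2OC)o1
F2 | step 8 | 2-[4,5-bis(benzyloxy)-2-methoxyphenyl]-6-iodo-3-methoxy-4H-pyran-4-one | COc1cc(OCc2ccccc2)c(OCc2ccccc2)cc1-c1oc(I)cc(=O)c1OC
F3 | step 8 | chloro{6-[4,5-bis(benzyloxy)-2-methoxyphenyl]-5-methoxy-4-oxo-4H-pyran-2-yl}magnesium (as its LiCl complex) | Cl[Mg]c1cc(=O)c(OC)c(-c2cc(OCc3ccccc3)c(OCc3ccccc3)cc2OC)o1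
F4 | step 8 | 2,3-di-tert-butoxy-4-hydroxy-4-{6-[4,5-bis(benzyloxy)-2-methoxyphenyl]-5-methoxy-4-oxo-4H-pyran-2-yl}cyclobut-2-en-1-one (racemic) | OC1(c2cc(=O)c(OC)c(-c3cc(OCc4ccccc4)c(OCc4ccccc4)cc3OC)o2)C(OC(C)(C)C)=C(OC(C)(C)C)C1=O
F5 | step 9 | 2-[4,5-bis(benzyloxy)-2-methoxyphenyl]-6,7-di-tert-butoxy-5,8-dihydroxy-3-methoxy-4H-chromen-4-one | COc1cc(OCc2ccccc2)c(OCc2ccccc2)cc1-c1oc2c(O)c(OC(C)(C)C)c(OC(C)(C)C)c(O)c2c(=O)c1OC
F6 | step 11 | 2-[4,5-bis(benzyloxy)-2-methoxyphenyl]-3,8-dimethoxy-4-oxo-4H-chromene-5,6,7-triyl triacetate | COc1cc(OCc2ccccc2)c(OCc2ccccc2)cc1-c1oc2c(OC)c(OC(C)=O)c(OC(C)=O)c(OC(C)=O)c2c(=O)c1OC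
F7 | step 11 | 2-[4,5-bis(benzyloxy)-2-methoxyphenyl]-7-hydroxy-3,8-dimethoxy-4-oxo-4H-chromene-5,6-diyl diacetate | COc1cc(OCc2ccccc2)c(OCc2ccccc2)cc1-c1oc2c(OC)c(O)c(OC(C)=O)c(OC(C)=O)c2c(=O)c1OC
F8 | step 11 | 7-(benzyloxy)-2-[4,5-bis(benzyloxy)-2-methoxyphenyl]-3,8-dimethoxy-4-oxo-4H-chromene-5,6-diyl diacetate | COc1cc(OCc2ccccc2)c(OCc2ccccc2)cc1-c1oc2c(OC)c(OCc3ccccc3)c(OC(C)=O)c(OC(C)=O)c2c(=O)c1OC
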